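**Retrosynthetic overview**

1. Chromanone numbering is used (O1, C2, C3, C4, C4a, C5–C8, C8a); ring A is the carbocycle C4a–C5–C6–C7–C8–C8a, ring B the pyranone, and R11 is (2R)-5-methyl-2-(2-methylprop-1-en-1-yl)hex-5-en-1-yl. The last disconnections are the methyl ester and the C6–prenyl bond, the latter made by dearomative Tsuji–Trost prenylation of aromatic chromanone ester 33, which copies the presumed biosynthetic C-prenylation.
2. Ring B is closed at O1–C2 by an intramolecular Mitsunobu reaction with inversion; its anti-aldol acyl chain is brought to C4a by a photo-Fries shift from O8a.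
3. Ring A is made aromatic, as pentasubstituted phenol 23, by a two-carbon ring expansion of siloxycyclobutenone 12 with ynol ether 18. Ring order: ring A (step 7), ring B (step 14), then the quaternary C6 (step 16).
4. The enabling feature is the phloroglucinol pattern of ring A: the O-bearing carbons C5, C7 and C8a alternate with the C-substituted carbons C4a, C6 and C8. This maps onto one ketene carbonyl (C8a) and two ynol-ether carbons (C7, C5), and C4a is the only ring CH.
5. Fragments: siloxyalkyne 7 (side-chain stereocentre by Rh-catalysed conjugate addition), half-ester 9 (benzylic stereocentre by anhydride desymmetrisation), acid 28 (C3 by Fráter–Seebach alkylation, C2 from the chiral pool and inverted on ring closure).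

Key step: step 7

Assumption: the target is one tautomer of an enolised β-triketone and is drawn as given; the sense of induction of the chiral catalysts in steps 2, 4 and 16 is assigned by analogy, and the mirror-image (or pseudo-enantiomeric) catalyst is used where a pilot run shows the opposite sense.

**Route**

Step 1
Reactants: 1 2-methylhexa-1,5-diene; 2 ethyl acrylate
Product: 3 ethyl (2E)-6-methylhepta-2,6-dienoate
Conditions: second-generation Grubbs catalyst (2 mol %), 2 (3 equiv), CH2Cl2, 40 °C
Reagents that add atoms: none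
Why: Olefin cross-metathesis: the monosubstituted alkene of 1 couples with the electron-poor acrylate to the (E)-enoate with loss of ethene, while the 1,1-disubstituted alkene is too hindered to compete.

Step 2
Reactants: 3 ethyl (2E)-6-methylhepta-2,6-dienoate; 4 (2-methylprop-1-en-1-yl)boronic acid
Product: 5 ethyl (3R)-6-methyl-3-(2-methylprop-1-en-1-yl)hept-6-enoate
Conditions: [Rh(OH)((S)-binap)]2 (3 mol %), 4 (2.5 equiv), 1,4-dioxane/H2O 10:1, 50 °C
Reagents that add atoms: none
Why: Hayashi–Miyaura reaction: the alkenyl–rhodium species formed by transmetallation adds 1,4 to the (E)-enoate inside the chiral pocket of (S)-BINAP, which fixes the enoate face and should set the (R) side-chain stereocentre; the isolated 1,1-disubstituted alkene is not an acceptor.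

Step 3
Reactants: 5 ethyl (3R)-6-methyl-3-(2-methylprop-1-en-1-yl)hept-6-enoate
Product: 7 triisopropyl{[(4R)-7-methyl-4-(2-methylprop-1-en-1-yl)oct-7-en-1-yn-1-yl]oxy}silane, via lithium ynolate 6 (not isolated)
Conditions: CH2Br2, lithium 2,2,6,6-tetramethylpiperidide (2 equiv), THF, −78 °C; n-BuLi, −78 °C → rt; iPr3SiOTf, −78 °C
Reagents that add atoms: dibromomethane, BrCBr; triisopropylsilyl trifluoromethanesulfonate, CC(C)[Si](OS(=O)(=O)C(F)(F)F)(C(C)C)C(C)C
Why: Kowalski ester homologation stopped at the ynolate: LiCHBr2 adds to the ester, bromine–lithium exchange on the dibromo-ketone enolate triggers the 1,2-shift of the alkyl group to ynolate 6, and the bulky silyl triflate traps it on oxygen; the β-stereocentre is not acidic and stays untouched.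

Step 4
Reactants: 8 3-phenylglutaric anhydride (4-phenyloxane-2,6-dione)
Product: 9 (3R)-5-methoxy-5-oxo-3-phenylpentanoic acid
Conditions: MeOH (10 equiv), (DHQ)2AQN (10 mol %), Et2O, −40 °C
Reagents that add atoms: methanol, CO
Why: Catalytic desymmetrising alcoholysis of a prochiral glutaric anhydride: the cinchona-derived amine activates methanol by general-base catalysis and selects one enantiotopic carbonyl group, which sets the benzylic stereocentre.

Step 5
Reactants: 9 (3R)-5-methoxy-5-oxo-3-phenylpentanoic acid; 7 siloxyalkyne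
Product: 12 methyl (3S)-3-{(1RS)-4-oxo-3-(R11)-2-[(triisopropylsilyl)oxy]cyclobut-2-en-1-yl}-3-phenylpropanoate, via acid chloride 10 (not isolated), via aldoketene 11 (not isolated)
Conditions: (COCl)2, cat. DMF, CH2Cl2, 0 °C → rt, evaporate; then 7, Et3N (slow addition), CH2Cl2, 0 °C → rt
Reagents that add atoms: none
Why: Dehydrochlorination of the acid chloride gives aldoketene 11, which undergoes the regioselective [2+2] cycloaddition with the nucleophilic silyl ynol ether (chain-bearing alkyne carbon to the ketene carbonyl carbon) to the 3-siloxycyclobutenone; the new ring stereocentre forms as a mixture and is erased in step 7.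

Step 6
Reactants: 13 2-(trimethylsilyl)ethanol; 14 trichloroethylene
Product: 18 [2-(ethynyloxy)ethyl]trimethylsilane, via dichlorovinyl ether 15 (not isolated), via chloroalkynyl ether 16 (not isolated), via lithium alkoxyacetylide 17 (not isolated)
Conditions: KH, THF, 0 °C; Cl2C=CHCl, −50 °C → rt; n-BuLi (2.2 equiv), −78 → −40 °C; H2O
Reagents that add atoms: none
Why: Dichlorovinyl ether route to ynol ethers: the potassium alkoxide adds to dichloroacetylene generated from trichloroethylene, and n-BuLi effects elimination and chlorine–lithium exchange to the lithium alkoxyacetylide, which is protonated on work-up.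

Step 7
Reactants: 12 siloxycyclobutenone; 18 [2-(ethynyloxy)ethyl]trimethylsilane
Product: 23 methyl (3R)-3-{2-hydroxy-5-(R11)-6-[(triisopropylsilyl)oxy]-4-[2-(trimethylsilyl)ethoxy]phenyl}-3-phenylpropanoate, via vinylketene 19 (not isolated), via 4-vinylcyclobutenone 20 (not isolated), via dienylketene 21 (not isolated), via cyclohexa-2,4-dienone 22 (not isolated)
Conditions: 18 (3 equiv), toluene, 80 °C (sealed tube), then 110 °C briefly
Reagents that add atoms: none
Why: Danheiser benzannulation in the oxygenated form known for resorcinols from siloxycyclobutenones and ynol ethers: 4π-electrocyclic opening of 12 (both ring epimers) gives vinylketene 19, which the ynol ether traps in a regioselective [2+2] cycloaddition (alkyne CH carbon to the ketene carbonyl carbon) that closes the four-membered ring of 20. A second 4π opening gives dienylketene 21, whose thermal 6π-electrocyclisation closes six-membered ring A by forming the C8–C8a bond (dienone 22), and tautomerisation gives phenol 23, so the four ring atoms of the cyclobutenone and the two alkyne carbons become ring A. No stereocentre is formed, since the sp3 ring atoms of 20 and 22 are transient, and the two side-chain stereocentres are not α to a carbonyl group and are not touched. The selectivity needed is regiochemical: the polarisation of the ketene (electrophilic carbonyl carbon) and of both ynol ethers (nucleophilic β-carbon) places the three oxygens 1,3,5, leaves C4a as the only ring CH, and puts the free OH on C8a, the silyl ether on C7 and the silylethyl ether on C5. An excess of the ynol ether should trap 19 before it dimerises, and the ester and the isolated alkenes are inert at these temperatures.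

Step 8
Reactants: 24 ethyl (3R)-3-hydroxybutanoate
Product: 25 ethyl (2R,3R)-3-hydroxy-2-methylbutanoate
Conditions: LiN(iPr)2 (2.2 equiv), THF, −50 → −20 °C; MeI, DMPU, −78 → −20 °C; 1 M HCl
Reagents that add atoms: iodomethane, CI
Why: Fráter–Seebach alkylation: the lithium-chelated dianion of the β-hydroxy ester is methylated on the face away from the C3 methyl group, which sets the (2R) centre (anti product).

Step 9
Reactants: 25 ethyl (2R,3R)-3-hydroxy-2-methylbutanoate
Product: 26 (2R,3R)-3-hydroxy-2-methylbutanoic acid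
Conditions: LiOH, THF/H2O, 0 °C → rt; then 1 M HCl
Reagents that add atoms: lithium hydroxide, [Li+].[OH-]
Why: Saponification of the ethyl ester under mild conditions that should not epimerise the α-centre.

Step 10
Reactants: 26 (2R,3R)-3-hydroxy-2-methylbutanoic acid
Product: 28 (2R,3R)-2-methyl-3-[(triethylsilyl)oxy]butanoic acid, via bis(triethylsilyl) derivative 27 (not isolated)
Conditions: Et3SiCl (2.2 equiv), imidazole, DMF, 0 °C; then K2CO3 (cat.), MeOH/H2O, 0 °C; pH 5 buffer
Reagents that add atoms: chlorotriethylsilane, CC[Si](Cl)(CC)CC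
Why: Silylation of both the hydroxyl and the carboxyl group followed by selective solvolysis of the labile silyl ester leaves the secondary triethylsilyl ether.

Step 11
Reactants: 23 phenol; 28 (2R,3R)-2-methyl-3-[(triethylsilyl)oxy]butanoic acid
Product: 29 methyl (3R)-3-{2-{[(2R,3R)-2-methyl-3-[(triethylsilyl)oxy]butanoyl]oxy}-5-(R11)-6-[(triisopropylsilyl)oxy]-4-[2-(trimethylsilyl)ethoxy]phenyl}-3-phenylpropanoate
Conditions: DCC, DMAP (cat.), CH2Cl2, 0 °C → rt
Reagents that add atoms: none
Why: Steglich esterification of the only free phenol (O8a); low temperature and catalytic DMAP should limit α-epimerisation of the branched acid.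

Step 12
Reactants: 29 aryl ester
Product: 30 methyl (3R)-3-{2-hydroxy-3-[(2R,3R)-2-methyl-3-[(triethylsilyl)oxy]butanoyl]-5-(R11)-6-[(triisopropylsilyl)oxy]-4-[2-(trimethylsilyl)ethoxy]phenyl}-3-phenylpropanoate
Conditions: hν (254 nm, quartz), degassed cyclohexane, rt
Reagents that add atoms: none
Why: Photo-Fries rearrangement: homolysis of the aryl ester O–acyl bond gives a caged phenoxyl/acyl radical pair that recombines at C4a, the only unsubstituted ortho position (the other ortho and the para position are blocked), with retention in the acyl radical, so the acyl group arrives next to O8a without any acid that would attack the side-chain alkenes.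

Step 13
Reactants: 30 silyl-protected aryl ketone
Product: 31 methyl (3R)-3-{2-hydroxy-3-[(2R,3R)-3-hydroxy-2-methylbutanoyl]-5-(R11)-6-[(triisopropylsilyl)oxy]-4-[2-(trimethylsilyl)ethoxy]phenyl}-3-phenylpropanoate
Conditions: PPTS (cat.), MeOH/CH2Cl2, 0 °C → rt
Reagents that add atoms: none
Why: Mild acid-catalysed methanolysis removes the secondary triethylsilyl ether selectively; the aryl triisopropylsilyl ether, the 2-(trimethylsilyl)ethyl ether and the alkenes should be inert to pyridinium p-toluenesulfonate.

Step 14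
Reactants: 31 β-hydroxy ketone
Product: 32 methyl (3R)-3-{(2S,3R)-2,3-dimethyl-4-oxo-6-(R11)-7-[(triisopropylsilyl)oxy]-5-[2-(trimethylsilyl)ethoxy]-3,4-dihydro-2H-chromen-8-yl}-3-phenylpropanoate
Conditions: PPh3, DIAD, THF, 0 °C → rt
Reagents that add atoms: none
Why: Intramolecular Mitsunobu etherification (6-exo-tet), the ring closure used for 2,3-dimethylchromanones: the phenol O8a–H displaces the activated secondary alcohol with inversion, turning the (2R,3R)-anti-aldol unit into the cis-(2S,3R)-chromanone while O5 is blocked.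

Step 15
Reactants: 32 protected chromanone
Product: 33 methyl (3R)-3-[(2S,3R)-5,7-dihydroxy-2,3-dimethyl-4-oxo-6-(R11)-3,4-dihydro-2H-chromen-8-yl]-3-phenylpropanoate
Conditions: Bu4NF (4 equiv), THF/DMF, 0 °C → rt; then AcOH
Reagents that add atoms: none
Why: Fluoride cleaves the aryl silyl ether and fragments the 2-(trimethylsilyl)ethyl ether with loss of ethene, and the phenoxides that form lower the acidity of H3, so the cis-chromanone should survive.

Step 16
Reactants: 33 5,7-dihydroxychromanone ester; 34 prenyl acetate (3-methylbut-2-en-1-yl acetate)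
Product: 35 methyl (3R)-3-[(2S,3R,6S)-4-hydroxy-2,3-dimethyl-6-(3-methylbut-2-en-1-yl)-5,7-dioxo-6-(R11)-2,3,6,7-tetrahydro-5H-chromen-8-yl]-3-phenylpropanoate
Conditions: 34 (1.05 equiv), Pd2(dba)3·CHCl3 (2.5 mol %), (R,R)-DACH-phenyl bisphosphine ligand (7.5 mol %), Et3N, CH2Cl2, 0 °C → rt
Reagents that add atoms: none
Why: Tsuji–Trost dearomative C-alkylation, as known for acylphloroglucinols and, with this ligand class, for the asymmetric allylic dearomatisation of naphthols: zerovalent palladium ionises prenyl acetate and the phenoxide attacks the unsubstituted allyl terminus through C6 (flanked by O5 and O7 and less hindered than C8), giving the linear prenyl group, while the chiral diphosphine on the π-allyl complex selects the ring face and should set the (6S) quaternary centre by catalyst control, the resident stereocentres being remote.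

Step 17
Reactants: 35 methyl ester of the target
Product: 36 (3R)-3-[(2S,3R,6S)-4-hydroxy-2,3-dimethyl-6-(3-methylbut-2-en-1-yl)-5,7-dioxo-6-(R11)-2,3,6,7-tetrahydro-5H-chromen-8-yl]-3-phenylpropanoic acid (CNP0155375.3)
Conditions: LiOH, THF/H2O, 0 °C → rt; then 1 M HCl to pH 4 at 0 °C
Reagents that add atoms: lithium hydroxide, [Li+].[OH-]
Why: Saponification of the primary methyl ester: the ring is deprotonated first to the β-triketone enolate, which shields H3 from enolisation, so the cis-chromanone and C6 should stay intact, and the brief cold acidification spares the alkenes.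

**Compound list**

1 | 2-methylhexa-1,5-diene | C=C(C)CCC=C | starting material
2 | ethyl acrylate | C=CC(=O)OCC | starting material
3 | ethyl (2E)-6-methylhepta-2,6-dienoate | C=C(C)CC/C=C/C(=O)OCC | intermediate
4 | (2-methylprop-1-en-1-yl)boronic acid | CC(C)=CB(O)O | starting material
5 | ethyl (3R)-6-methyl-3-(2-methylprop-1-en-1-yl)hept-6-enoate | C=C(C)CC[C@@H](C=C(C)C)CC(=O)OCC | intermediate
6 | lithium (4R)-7-methyl-4-(2-methylprop-1-en-1-yl)oct-7-en-1-yn-1-olate (not isolated) | C=C(C)CC[C@@H](C=C(C)C)CC#C[O-].[Li+] | intermediate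
7 | triisopropyl{[(4R)-7-methyl-4-(2-methylprop-1-en-1-yl)oct-7-en-1-yn-1-yl]oxy}silane | C=C(C)CC[C@@H](C=C(C)C)CC#CO[Si](C(C)C)(C(C)C)C(C)C | intermediate
8 | 3-phenylglutaric anhydride | O=C1CC(c2ccccc2)CC(=O)O1 | starting material
9 | (3R)-5-methoxy-5-oxo-3-phenylpentanoic acid | OC(=O)C[C@H](CC(=O)OC)c1ccccc1 | intermediate
10 | methyl (3S)-5-chloro-5-oxo-3-phenylpentanoate (not isolated) | ClC(=O)C[C@H](CC(=O)OC)c1ccccc1 | intermediate
11 | methyl (3S)-5-oxo-3-phenylpent-4-enoate, aldoketene (not isolated) | O=C=C[C@H](CC(=O)OC)c1ccccc1 | intermediate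
12 | methyl (3S)-3-{(1RS)-4-oxo-3-(R11)-2-[(triisopropylsilyl)oxy]cyclobut-2-en-1-yl}-3-phenylpropanoate | O=C1C(C[C@H](C=C(C)C)CCC(C)=C)=C(O[Si](C(C)C)(C(C)C)C(C)C)C1[C@H](CC(=O)OC)c1ccccc1 | intermediate
13 | 2-(trimethylsilyl)ethanol | C[Si](C)(C)CCO | starting material
14 | trichloroethylene | ClC=C(Cl)Cl | starting material
15 | (E)-{2-[(1,2-dichloroethenyl)oxy]ethyl}trimethylsilane (not isolated) | Cl/C=C(/Cl)OCC[Si](C)(C)C | intermediate
16 | {2-[(chloroethynyl)oxy]ethyl}trimethylsilane (not isolated) | ClC#COCC[Si](C)(C)C | intermediate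
17 | lithium [2-(trimethylsilyl)ethoxy]acetylide (not isolated) | [Li]C#COCC[Si](C)(C)C | intermediate
18 | [2-(ethynyloxy)ethyl]trimethylsilane | C#COCC[Si](C)(C)C | intermediate
19 | vinylketene from ring opening of 12 (not isolated) | O=C=C(C[C@H](C=C(C)C)CCC(C)=C)/C(O[Si](C(C)C)(C(C)C)C(C)C)=C/[C@H](CC(=O)OC)c1ccccc1 | intermediate
20 | 4-vinylcyclobutenone from the [2+2] cycloaddition of 19 and 18 (not isolated) | O=C1C=C(OCC[Si](C)(C)C)C1(C[C@H](C=C(C)C)CCC(C)=C)/C(O[Si](C(C)C)(C(C)C)C(C)C)=C/[C@H](CC(=O)OC)c1ccccc1 | intermediate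
21 | dienylketene from ring opening of 20 (not isolated) | O=C=C/C(OCC[Si](C)(C)C)=C(C[C@H](C=C(C)C)CCC(C)=C)\C(O[Si](C(C)C)(C(C)C)C(C)C)=C\[C@H](CC(=O)OC)c1ccccc1 | intermediate
22 | cyclohexa-2,4-dienone from 6π closure of 21 (not isolated) | O=C1C=C(OCC[Si](C)(C)C)C(C[C@H](C=C(C)C)CCC(C)=C)=C(O[Si](C(C)C)(C(C)C)C(C)C)C1[C@H](CC(=O)OC)c1ccccc1 | intermediate
23 | methyl (3R)-3-{2-hydroxy-5-(R11)-6-[(triisopropylsilyl)oxy]-4-[2-(trimethylsilyl)ethoxy]phenyl}-3-phenylpropanoate | Oc1cc(OCC[Si](C)(C)C)c(C[C@H](C=C(C)C)CCC(C)=C)c(O[Si](C(C)C)(C(C)C)C(C)C)c1[C@H](CC(=O)OC)c1ccccc1 | intermediate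
24 | ethyl (3R)-3-hydroxybutanoate | C[C@@H](O)CC(=O)OCC | starting material
25 | ethyl (2R,3R)-3-hydroxy-2-methylbutanoate | C[C@@H](O)[C@@H](C)C(=O)OCC | intermediate
26 | (2R,3R)-3-hydroxy-2-methylbutanoic acid | C[C@@H](O)[C@@H](C)C(=O)O | intermediate
27 | triethylsilyl (2R,3R)-2-methyl-3-[(triethylsilyl)oxy]butanoate (not isolated) | C[C@@H](O[Si](CC)(CC)CC)[C@@H](C)C(=O)O[Si](CC)(CC)CC | intermediate
28 | (2R,3R)-2-methyl-3-[(triethylsilyl)oxy]butanoic acid | C[C@@H](O[Si](CC)(CC)CC)[C@@H](C)C(=O)O | intermediate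
29 | aryl ester of 23 at O8a with the acyl group of 28 | C[C@@H](O[Si](CC)(CC)CC)[C@@H](C)C(=O)Oc1cc(OCC[Si](C)(C)C)c(C[C@H](C=C(C)C)CCC(C)=C)c(O[Si](C(C)C)(C(C)C)C(C)C)c1[C@H](CC(=O)OC)c1ccccc1 | intermediate
30 | ortho-hydroxyaryl ketone (acyl group at C4a, silyl ether on the side-chain hydroxyl) | C[C@@H](O[Si](CC)(CC)CC)[C@@H](C)C(=O)c1c(O)c([C@H](CC(=O)OC)c2ccccc2)c(O[Si](C(C)C)(C(C)C)C(C)C)c(C[C@H](C=C(C)C)CCC(C)=C)c1OCC[Si](C)(C)C | intermediate
31 | ortho-hydroxyaryl (2R,3R)-3-hydroxy-2-methylbutanoyl ketone | C[C@@H](O)[C@@H](C)C(=O)c1c(O)c([C@H](CC(=O)OC)c2ccccc2)c(O[Si](C(C)C)(C(C)C)C(C)C)c(C[C@H](C=C(C)C)CCC(C)=C)c1OCC[Si](C)(C)C | intermediate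
32 | methyl (3R)-3-{(2S,3R)-2,3-dimethyl-4-oxo-6-(R11)-7-[(triisopropylsilyl)oxy]-5-[2-(trimethylsilyl)ethoxy]-3,4-dihydro-2H-chromen-8-yl}-3-phenylpropanoate | O=C1[C@H](C)[C@H](C)Oc2c1c(OCC[Si](C)(C)C)c(C[C@H](C=C(C)C)CCC(C)=C)c(O[Si](C(C)C)(C(C)C)C(C)C)c2[C@H](CC(=O)OC)c1ccccc1 | intermediate
33 | methyl (3R)-3-[(2S,3R)-5,7-dihydroxy-2,3-dimethyl-4-oxo-6-(R11)-3,4-dihydro-2H-chromen-8-yl]-3-phenylpropanoate | O=C1[C@H](C)[C@H](C)Oc2c1c(O)c(C[C@H](C=C(C)C)CCC(C)=C)c(O)c2[C@H](CC(=O)OC)c1ccccc1 | intermediate
34 | prenyl acetate | CC(C)=CCOC(C)=O | starting material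
35 | methyl ester of the target, (2S,3R,6S) ring stereocentres | C=C(C)CC[C@@H](C=C(C)C)C[C@@]1(CC=C(C)C)C(=O)C2=C(O)[C@H](C)[C@H](C)OC2=C([C@H](CC(=O)OC)c2ccccc2)C1=O | intermediate
36 | CNP0155375.3 | C=C(C)CC[C@@H](C=C(C)C)C[C@@]1(CC=C(C)C)C(=O)C2=C(O)[C@H](C)[C@H](C)OC2=C([C@H](CC(=O)O)c2ccccc2)C1=O | target

**Step count**

Total: 17 steps. Longest linear sequence: 12 steps (steps 1, 2, 3, 5, 7, 11, 12, 13, 14, 15, 16, 17).

**Steps most likely to fail**

Step 16. The chiral π-allyl complex may discriminate poorly between the two faces of the nearly planar phenoxide, and O-alkylation, C8-alkylation or a second prenylation may compete. The fallback sets out from 33 and uses the classical base-mediated C-prenylation of the lupulone series (prenyl bromide, NaOMe, MeOH, 0 °C, short reaction time). This should give 35 together with its C6 epimer, the (6R)-diastereomer of 35 F6, and the two diastereomers would be separated by preparative HPLC. The route is rejoined at 35.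

Step 12. The radical pair may escape the solvent cage (giving back phenol 23), the acyl radical may lose CO, and light absorption by the product may stall the conversion. The fallback sets out from 23. Bromination at the only free ring position with NBS (CH2Cl2, −78 °C) gives methyl (3R)-3-{3-bromo-2-hydroxy-5-(R11)-6-[(triisopropylsilyl)oxy]-4-[2-(trimethylsilyl)ethoxy]phenyl}-3-phenylpropanoate F4. Steglich esterification with 28 (DCC, cat. DMAP) gives the ortho-bromoaryl ester of F4 with acid 28 F5. Bromine–lithium exchange (t-BuLi, THF, −100 °C) then triggers the anionic ortho-Fries 1,3-acyl shift, and the route is rejoined at 30.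

Step 2. The alkenylboronic acid may protodeboronate faster than it adds, and enantiofacial control on an acyclic β-alkyl enoate may be incomplete. The fallback sets out from 3 and replaces catalyst control by an auxiliary. Saponification (LiOH, THF/H2O) gives (2E)-6-methylhepta-2,6-dienoic acid F1. Acylation of commercial (4S)-4-phenyl-1,3-oxazolidin-2-one (DCC, cat. DMAP, CH2Cl2) gives (4S)-3-[(2E)-6-methylhepta-2,6-dienoyl]-4-phenyl-1,3-oxazolidin-2-one F2. Copper-mediated conjugate addition of (2-methylprop-1-en-1-yl)magnesium bromide (CuBr·SMe2, THF, −40 °C), anti to the phenyl group of the chelated s-cis imide, gives (4S)-3-[(3R)-6-methyl-3-(2-methylprop-1-en-1-yl)hept-6-enoyl]-4-phenyl-1,3-oxazolidin-2-one F3. Ethanolysis with EtOMgBr (THF, 0 °C) releases the auxiliary, and the route is rejoined at 5.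

**Further compounds**

F1 | step 2 | (2E)-6-methylhepta-2,6-dienoic acid | C=C(C)CC/C=C/C(=O)O
F2 | step 2 | (4S)-3-[(2E)-6-methylhepta-2,6-dienoyl]-4-phenyl-1,3-oxazolidin-2-one | C=C(C)CC/C=C/C(=O)N1[C@@H](c2ccccc2)COC1=O
F3 | step 2 | (4S)-3-[(3R)-6-methyl-3-(2-methylprop-1-en-1-yl)hept-6-enoyl]-4-phenyl-1,3-oxazolidin-2-one | C=C(C)CC[C@@H](C=C(C)C)CC(=O)N1[C@@H](c2ccccc2)COC1=O
F4 | step 12 | methyl (3R)-3-{3-bromo-2-hydroxy-5-(R11)-6-[(triisopropylsilyl)oxy]-4-[2-(trimethylsilyl)ethoxy]phenyl}-3-phenylpropanoate | Oc1c(Br)c(OCC[Si](C)(C)C)c(C[C@H](C=C(C)C)CCC(C)=C)c(O[Si](C(C)C)(C(C)C)C(C)C)c1[C@H](CC(=O)OC)c1ccccc1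
F5 | step 12 | ortho-bromoaryl ester of F4 with acid 28 | C[C@@H](O[Si](CC)(CC)CC)[C@@H](C)C(=O)Oc1c(Br)c(OCC[Si](C)(C)C)c(C[C@H](C=C(C)C)CCC(C)=C)c(O[Si](C(C)C)(C(C)C)C(C)C)c1[C@H](CC(=O)OC)c1ccccc1
F6 | step 16 | (6R)-diastereomer of 35 | C=C(C)CC[C@@H](C=C(C)C)C[C@]1(CC=C(C)C)C(=O)C2=C(O)[C@H](C)[C@H](C)OC2=C([C@H](CC(=O)OC)c2ccccc2)C1=O
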